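**Plan**

- Retrosynthesis: coelenterazine is read as the aromatic tautomer of a 2-arylidene-5,8-dihydroimidazo[1,2-a]pyrazin-3-one. Cut N7–C6 (imine), then N4–C8a (amidine C–N of the imidazolone), then C2=CH–Ar (aldol type).
- This leads to Boc-Phe-Gly-OH, an aryl aldehyde and an α-aminoketone, which is the presumed biogenetic Phe/Tyr/Tyr pattern: N7–C8–C8a from Phe, N1–C2–C3 from (dehydro)Tyr, N4–C5–C6 from a β-oxotyramine unit.
- Forward: (1) an Erlenmeyer azlactone sets C2=CH–Ar; (2) aminolysis and cyclodehydration close the imidazolone ring (N4–C8a), giving a GFP-chromophore-type intermediate; (3) acid unmasks N7, which closes the pyrazine ring on C6, and proton shifts aromatize the bicycle.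
- Enabling feature: in the 5,8-dihydropyrazine ring, C8–H and one C5–H are exactly the two hydrogens that the exocyclic C2=CH–Ar bond lacks. Ring closure plus tautomerization is therefore redox-neutral, with no late oxidation of the air-sensitive core and no preformed trisubstituted aminopyrazine.
- Stereochemistry: none in the target; the Phe-derived centre (C8) and the Z-alkene are both erased in step 3.

Key step: step 3

Remark: the target SMILES has no stereocentre and no stereogenic double bond, so the target is one achiral compound and the single-enantiomer requirement is void. The Phe-derived carbon may epimerize under steps 1–2; it is drawn undefined from compound 3 on, which is of no consequence.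

**Route**

Step 1
Reactants: 1 N-Boc-L-phenylalanylglycine; 2 4-(tert-butoxy)benzaldehyde
Product: 4 (Z)-4-(4-tert-butoxybenzylidene)-2-[1-(tert-butoxycarbonylamino)-2-phenylethyl]-1,3-oxazol-5(4H)-one, via saturated oxazolone 3 (not isolated)
Conditions: Ac2O, NaOAc, 80 °C
Reagents that add atoms: none
Why: Erlenmeyer–Plöchl azlactone synthesis: the acylglycine terminus cyclodehydrates to the 5(4H)-oxazolone, whose acidic C4–H2 condenses with the aldehyde (Perkin-type aldol/dehydration) to give the thermodynamically preferred Z-arylidene azlactone; the tert-butyl ether and the carbamate should be inert to acetate/acetic anhydride.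

Step 2
Reactants: 4 (Z)-azlactone; 5 2-amino-1-(4-hydroxyphenyl)ethan-1-one hydrochloride
Product: 7 tert-butyl N-{1-[(4Z)-4-(4-tert-butoxybenzylidene)-1-[2-(4-hydroxyphenyl)-2-oxoethyl]-5-oxo-4,5-dihydro-1H-imidazol-2-yl]-2-phenylethyl}carbamate, via dehydrotripeptide amide 6 (not isolated)
Conditions: Et3N, THF/DMF, 0 °C → rt; then HMDS, pyridine, 100 °C; MeOH/aq NH4Cl work-up
Reagents that add atoms: none
Why: Aminolysis of the unsaturated azlactone at C5 by the amine (freed in the presence of the acylating agent, so that it is acylated before it can self-condense) gives the diamide; silylative cyclodehydration then lets the new amide nitrogen attack the neighbouring amide carbonyl (5-exo-trig) to form the 4-arylidene-imidazol-5-one, the standard construction of GFP-chromophore-type imidazolones.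

Step 3
Reactants: 7 Boc/tert-butyl-protected arylidene imidazolone
Product: 10 coelenterazine [8-benzyl-2-(4-hydroxybenzyl)-6-(4-hydroxyphenyl)imidazo[1,2-a]pyrazin-3(7H)-one], via amino imidazolone 8 (not isolated), via arylidene dihydroimidazopyrazinone 9 (not isolated)
Conditions: TFA/H2O 95:5, 0 °C → rt, Ar; evaporate; then NaOAc, AcOH/EtOH 1:9 (degassed), 70 °C, Ar
Reagents that add atoms: none
Why: Proposed new method: acid removes the Boc group and the aryl tert-butyl ether, and on buffering the freed amine N7 condenses with the aryl ketone carbon C6 (6-exo-trig addition, then dehydration) to close the pyrazine ring as the 5,8-dihydro compound 9, an ordinary intramolecular ketimine formation. Compound 9 is a non-aromatic tautomer of the target: C8–H lies α to the amidine carbon C8a and on the imine nitrogen N7 (an amino-acid ketimine type C–H), so acetate/acetic acid should move it through the ene-diamine C8=C8a–N1H to the exocyclic benzylidene carbon (N1 lone pair pushes, C-protonation, loss of N1–H gives N1=C2), and an imine–enamine shift of one C5–H to N7 then gives the 7H-imidazo[1,2-a]pyrazin-3-one. The closest known reaction types are the acid- or base-catalysed isoaromatization of exocyclic arylidene dihydro(hetero)arenes to benzyl (hetero)arenes and the 1,3-prototropic (2-azaallyl) shift of α-amino-acid ketimines; the driving force is the aromatic 3-hydroxyimidazo[1,2-a]pyrazine π-system. No stereocentre is formed, and both the C8 centre and the Z-alkene are erased, so neither configuration nor alkene geometry matters. The selectivity needed is chemoselectivity of the amine for the ketone, which the ring geometry secures: the C8a substituent and N4–CH2 sit on adjacent ring atoms, so the six-membered imine is the only unstrained closure, while aza-Michael addition to the exocyclic carbon would need the transoid C8a=N1–C2=C unit inside a six-membered ring; oxygen is excluded because the product autoxidizes.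

**Compound list**

1 | N-Boc-L-phenylalanylglycine | CC(C)(C)OC(=O)N[C@@H](Cc1ccccc1)C(=O)NCC(=O)O | starting material
2 | 4-(tert-butoxy)benzaldehyde | CC(C)(C)Oc1ccc(C=O)cc1 | starting material
3 | tert-butyl N-[1-(5-oxo-4,5-dihydro-1,3-oxazol-2-yl)-2-phenylethyl]carbamate | CC(C)(C)OC(=O)NC(Cc1ccccc1)C1=NCC(=O)O1 | intermediate (not isolated)
4 | (Z)-4-(4-tert-butoxybenzylidene)-2-[1-(tert-butoxycarbonylamino)-2-phenylethyl]-1,3-oxazol-5(4H)-one | CC(C)(C)OC(=O)NC(Cc1ccccc1)C1=N/C(=C\c2ccc(OC(C)(C)C)cc2)C(=O)O1 | intermediate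
5 | 2-amino-1-(4-hydroxyphenyl)ethan-1-one hydrochloride | [Cl-].[NH3+]CC(=O)c1ccc(O)cc1 | starting material
6 | (Z)-Boc-Phe-ΔTyr(tBu) N-[2-(4-hydroxyphenyl)-2-oxoethyl]amide | CC(C)(C)OC(=O)NC(Cc1ccccc1)C(=O)N/C(=C\c1ccc(OC(C)(C)C)cc1)C(=O)NCC(=O)c1ccc(O)cc1 | intermediate (not isolated)
7 | tert-butyl N-{1-[(4Z)-4-(4-tert-butoxybenzylidene)-1-[2-(4-hydroxyphenyl)-2-oxoethyl]-5-oxo-4,5-dihydro-1H-imidazol-2-yl]-2-phenylethyl}carbamate | CC(C)(C)OC(=O)NC(Cc1ccccc1)C1=N/C(=C\c2ccc(OC(C)(C)C)cc2)C(=O)N1CC(=O)c1ccc(O)cc1 | intermediate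
8 | (4Z)-2-(1-amino-2-phenylethyl)-4-(4-hydroxybenzylidene)-1-[2-(4-hydroxyphenyl)-2-oxoethyl]-1H-imidazol-5(4H)-one | NC(Cc1ccccc1)C1=N/C(=C\c2ccc(O)cc2)C(=O)N1CC(=O)c1ccc(O)cc1 | intermediate (not isolated)
9 | (Z)-8-benzyl-2-(4-hydroxybenzylidene)-6-(4-hydroxyphenyl)-5,8-dihydroimidazo[1,2-a]pyrazin-3(2H)-one | O=C1N2CC(c3ccc(O)cc3)=NC(Cc3ccccc3)C2=N/C1=C\c1ccc(O)cc1 | intermediate (not isolated)
10 | coelenterazine, 8-benzyl-2-(4-hydroxybenzyl)-6-(4-hydroxyphenyl)imidazo[1,2-a]pyrazin-3(7H)-one | O=c1c(Cc2ccc(O)cc2)nc2c(Cc3ccccc3)[nH]c(-c3ccc(O)cc3)cn1-2 | target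

**Step count and risks**

Total step count: 3. Longest linear sequence: 3.

Steps most likely to fail:

1. Step 3 (proposed new method). The proton shifts may stall after ring closure, at the cyclic imine or at a partly shifted tautomer, and adventitious oxygen may dehydrogenate the electron-rich bicycle.
   Fallback with known chemistry, setting out from 7 and returning at 10: 7 is deprotected and cyclized as above to 9. Instead of relying on tautomerization, the 5,8-dihydropyrazine ring is deliberately dehydrogenated with activated MnO2 (CH2Cl2/MeOH, rt), a standard dihydropyrazine aromatization, to the fully conjugated (Z)-8-benzyl-2-(4-hydroxybenzylidene)-6-(4-hydroxyphenyl)imidazo[1,2-a]pyrazin-3(2H)-one (dehydrocoelenterazine) F1, which is isolated. Conjugate hydride addition to the benzylidene carbon of F1 with NaBH4 (MeOH/CH2Cl2, 0 °C, Ar), followed by acidic quench, should give 10.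

2. Step 2. The liberated α-aminoketone may self-condense before it is acylated, and the cyclodehydration may go astray through enolization or O-attack of the phenacyl amide (oxazole-type closure) instead of N-attack on the neighbouring amide carbonyl.
   Fallback, setting out from 4 and returning at 7: the ketone is carried at the alcohol oxidation level. Azlactone 4 is opened with racemic octopamine hydrochloride (2-amino-1-(4-hydroxyphenyl)ethanol hydrochloride; Et3N, THF/DMF, rt) to the (Z)-Boc-Phe-ΔTyr(tBu) N-[2-hydroxy-2-(4-hydroxyphenyl)ethyl]amide F2. HMDS/pyridine at 100 °C followed by methanolic desilylation gives the N-(2-hydroxy-2-arylethyl) arylidene imidazolone F3. Its para-hydroxybenzylic alcohol is then oxidized with DDQ in dioxane (via the quinone methide) to ketone 7.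

3. Step 1. In hot acetic anhydride the Boc group may be lost or the 2-(α-amidoalkyl)oxazolone may decompose through its 2-alkylidene tautomer, and condensation with the electron-rich aldehyde may be sluggish.
   Fallback, setting out from 2 and returning at 4: olefination replaces the azlactone condensation. Methyl 2-[(N-Boc-L-phenylalanyl)amino]-2-(dimethoxyphosphoryl)acetate F4 is made from commercial Cbz-α-phosphonoglycine trimethyl ester (H2, Pd/C, then Boc-L-Phe-OH, EDC/HOBt). Horner–Wadsworth–Emmons reaction of F4 with 2 (DBU, CH2Cl2, rt) gives the (Z)-dehydrodipeptide methyl ester Boc-Phe-ΔTyr(tBu)-OMe F5. Saponification (LiOH, THF/H2O) gives the acid Boc-Phe-ΔTyr(tBu)-OH F6, and carbodiimide cyclodehydration (EDC·HCl, CH2Cl2, 0 °C) closes it to azlactone 4.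

**Further compounds**

F1 | step 3 | (Z)-8-benzyl-2-(4-hydroxybenzylidene)-6-(4-hydroxyphenyl)imidazo[1,2-a]pyrazin-3(2H)-one (dehydrocoelenterazine) | O=C1N2C=C(c3ccc(O)cc3)N=C(Cc3ccccc3)C2=N/C1=C\c1ccc(O)cc1
F2 | step 2 | (Z)-Boc-Phe-ΔTyr(tBu) N-[2-hydroxy-2-(4-hydroxyphenyl)ethyl]amide | CC(C)(C)OC(=O)NC(Cc1ccccc1)C(=O)N/C(=C\c1ccc(OC(C)(C)C)cc1)C(=O)NCC(O)c1ccc(O)cc1
F3 | step 2 | tert-butyl N-{1-[(4Z)-4-(4-tert-butoxybenzylidene)-1-[2-hydroxy-2-(4-hydroxyphenyl)ethyl]-5-oxo-4,5-dihydro-1H-imidazol-2-yl]-2-phenylethyl}carbamate | CC(C)(C)OC(=O)NC(Cc1ccccc1)C1=N/C(=C\c2ccc(OC(C)(C)C)cc2)C(=O)N1CC(O)c1ccc(O)cc1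
F4 | step 1 | methyl 2-[(N-Boc-L-phenylalanyl)amino]-2-(dimethoxyphosphoryl)acetate | CC(C)(C)OC(=O)N[C@@H](Cc1ccccc1)C(=O)NC(C(=O)OC)P(=O)(OC)OC
F5 | step 1 | methyl (Z)-2-[(N-Boc-L-phenylalanyl)amino]-3-(4-tert-butoxyphenyl)prop-2-enoate | CC(C)(C)OC(=O)N[C@@H](Cc1ccccc1)C(=O)N/C(=C\c1ccc(OC(C)(C)C)cc1)C(=O)OC
F6 | step 1 | (Z)-2-[(N-Boc-L-phenylalanyl)amino]-3-(4-tert-butoxyphenyl)prop-2-enoic acid | CC(C)(C)OC(=O)N[C@@H](Cc1ccccc1)C(=O)N/C(=C\c1ccc(OC(C)(C)C)cc1)C(=O)O
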